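**Plan**
- Numbering (caryophyllane): cyclobutane C1/C9/C10/C11 (CMe2 on C1); nine-membered ring C1–C9; C4 = O-bearing quaternary carbon, C5 = its CH neighbour, C8 = methylidene carbon, C1′ = CHPh.
- Retrosynthesis cuts, in order: the two aryl–CHO bonds and the two O–Me bonds; C8–C9 (nine-membered ring); C3–C4 together with the C2–C3 unsaturation; C5–C6; C1′–Ph; in the other fragment the cyclobutane bonds C1–C11 and C9–C10 of a cyclopentenone–isobutene photoadduct.
- Enabling feature: C8–C9 joins a cyclobutane CH (C9) to the sp2 carbon C8 that already carries the methylidene. C9 can pass through a planar radical that neither ring-opens nor eliminates, and its configuration is reset on bond formation, so a carboxyl group on C9 and a bromine on C8 suffice.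
- Forward: the benzopyranone ring of 5,7-dimethoxycoumarin is kept and elaborated to the chroman (phenylation, C5 alkylation and inversion, C4 methylenation/ketalisation/alkynylation). The cyclobutane arises by [2+2] photocycloaddition and ketone cleavage. The nine-membered ring is closed last, followed by demethylation and diformylation.
- Stereochemistry: C1′ from the Rh/SEGPHOS conjugate addition; C5 by kinetic protonation anti to phenyl; C4 by nucleophile attack anti to the C5 and C1′ substituents; C1 from the resolved photoadduct; C9 in the ring closure (trans-fused cyclobutane).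

Key step: step 16

Remarks on the chemistry:
- C9 of compounds 16–22 is drawn cis to the C1 side chain. Partial epimerisation at this ester α-carbon is harmless because C9 is reset in step 16.
- The (R)-antipode of SEGPHOS is assumed to give the (4R)-lactone, by analogy with the phenylation of simple coumarins; if the sense proves opposite, the (S)-ligand is used.

**Route**

Step 1
Reactants: 1 5,7-dimethoxycoumarin; 2 phenylboronic acid
Product: 3 (4R)-5,7-dimethoxy-4-phenylchroman-2-one
Conditions: Rh(acac)(C2H4)2 (3 mol %), (R)-SEGPHOS (3.3 mol %), 2 (5 equiv), dioxane/H2O 10:1, 60 °C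
Reagents that add atoms: none
Why: Hayashi–Miyaura rhodium-catalysed asymmetric 1,4-addition of an arylboronic acid to a coumarin, in which the chiral bisphosphine–Rh–phenyl species selects one face of C3=C4 and so sets C1′; excess boronic acid compensates for the electron-rich, peri-methoxylated acceptor.

Step 2
Reactants: 4 2,4-dibromobut-1-ene
Product: 5 2-bromo-4-iodobut-1-ene
Conditions: NaI, acetone, reflux
Reagents that add atoms: sodium iodide, [Na+].[I-]
Why: Finkelstein exchange, which touches only the sp3 C–Br bond and provides a primary iodide reactive enough for enolate alkylation at low temperature.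

Step 3
Reactants: 3 (4R)-5,7-dimethoxy-4-phenylchroman-2-one; 5 2-bromo-4-iodobut-1-ene
Product: 6 (3S,4R)-3-(3-bromobut-3-en-1-yl)-5,7-dimethoxy-4-phenylchroman-2-one (3,4-trans)
Conditions: LiN(SiMe3)2, THF, −78 °C; then 5, DMPU, −78 → −30 °C
Reagents that add atoms: none
Why: Lactone enolate alkylation (SN2); the 4-phenyl group sits pseudo-axial next to the 5-methoxy group and shields one face, so the electrophile enters anti to it and gives the trans isomer, whose C5 configuration is corrected in step 4.

Step 4
Reactants: 6 trans-lactone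
Product: 7 (3R,4R)-3-(3-bromobut-3-en-1-yl)-5,7-dimethoxy-4-phenylchroman-2-one (3,4-cis)
Conditions: LiN(i-Pr)2 (1.1 equiv), THF, −78 °C; AcOH in THF, −78 °C; pH 7 buffer
Reagents that add atoms: none
Why: Enolate formation followed by kinetic protonation, in which the proton is delivered to the face anti to the pseudo-axial phenyl group and leaves the side chain cis to phenyl, the C5 configuration of the target.

Step 5
Reactants: 7 cis-lactone
Product: 9 (3R,4R)-3-(3-bromobut-3-en-1-yl)-2,5,7-trimethoxy-2-methyl-4-phenylchroman (anomer mixture at C2), via 2-methylidenechroman 8 (not isolated)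
Conditions: Cp2TiMe2, toluene, 70 °C, dark; filtration through basic alumina; then MeOH, PPTS (cat.), 0 °C
Reagents that add atoms: dimethyltitanocene, [Ti+4].[CH3-].[CH3-].[cH-]1cccc1.[cH-]1cccc1; methanol, CO
Why: Petasis methylenation of the lactone carbonyl followed by acid-catalysed Markovnikov addition of methanol to the exocyclic enol ether; neither stage is basic, so the epimerisable C5 centre is kept and the methyl group of C4 is in place before the carbon nucleophile arrives.

Step 6
Reactants: 10 cyclopent-2-enone; 11 isobutene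
Product: 12 cis-6,6-dimethylbicyclo[3.2.0]heptan-2-one (racemic)
Conditions: hν (Pyrex, λ > 300 nm), 11 (excess), CH2Cl2, −40 °C; separation from the minor 7,7-dimethyl isomer
Reagents that add atoms: none
Why: Enone–alkene [2+2] photocycloaddition, which gives the cis-fused head-to-tail adduct with the CMe2 carbon on the enone β-carbon, i.e. the C1–C11 and C9–C10 bonds of the target.

Step 7
Reactants: 12 racemic photoadduct
Product: 13 (S)-S-{[(1S,2R,5S)-2-hydroxy-6,6-dimethylbicyclo[3.2.0]heptan-2-yl]methyl}-N-methyl-S-phenylsulfoximine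
Conditions: (S)-N,S-dimethyl-S-phenylsulfoximine, n-BuLi, THF, −78 °C; aq NH4Cl; chromatographic separation of the two exo adducts
Reagents that add atoms: (S)-N,S-dimethyl-S-phenylsulfoximine, CN=[S@@](C)(=O)c1ccccc1
Why: Johnson sulfoximine resolution, in which the lithiated sulfoximine adds to the convex face of each ketone enantiomer to give two separable diastereomers; the one derived from the (1S,5S)-ketone is taken on.

Step 8
Reactants: 13 sulfoximine adduct
Product: 14 (1S,5S)-6,6-dimethylbicyclo[3.2.0]heptan-2-one
Conditions: toluene, 110 °C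
Reagents that add atoms: none
Why: Thermal retro-addition of the β-hydroxysulfoximine, which returns the enantiopure ketone and the recoverable sulfoximine without touching the ring-fusion centres.

Step 9
Reactants: 14 (1S,5S)-ketone
Product: 15 (1S,5S)-3-hydroxy-6,6-dimethylbicyclo[3.2.0]heptan-2-one (C3 epimers)
Conditions: KN(SiMe3)2, THF, −78 °C; 2-(phenylsulfonyl)-3-phenyloxaziridine; aq NH4Cl
Reagents that add atoms: 2-(phenylsulfonyl)-3-phenyloxaziridine, O=S(=O)(c1ccccc1)N1OC1c1ccccc1
Why: Davis hydroxylation of the kinetic potassium enolate, which forms at the CH2 group because enolisation toward the ring-fusion carbon would place a double bond exocyclic to the cyclobutane.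

Step 10
Reactants: 15 α-hydroxy ketone
Product: 16 methyl (1S,2S)-3,3-dimethyl-2-(2-oxoethyl)cyclobutane-1-carboxylate (cis)
Conditions: Pb(OAc)4, MeOH/CH2Cl2 1:1, 0 °C
Reagents that add atoms: methanol, CO
Why: Criegee-type glycol-like cleavage of an α-ketol in methanol, which turns the ketone carbon into the methyl ester on C9 and the carbinol carbon into the aldehyde C3, leaving C1 non-enolisable.

Step 11
Reactants: 16 ester aldehyde
Product: 17 methyl (1S,2S)-2-ethynyl-3,3-dimethylcyclobutane-1-carboxylate (cis)
Conditions: C4F9SO2F, P2-Et phosphazene base, DMF, −20 °C → rt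
Reagents that add atoms: none
Why: One-pot alkenyl nonaflate formation and β-elimination converts the CH2–CHO unit into a terminal alkyne with the same two carbons (C2, C3); an aldehyde-derived nonaflate can only eliminate to the alkyne, so C1 is not involved.

Step 12
Reactants: 9 methyl ketal; 17 alkyne ester
Product: 19 methyl (1S,2S)-2-{[(2R,3R,4R)-3-(3-bromobut-3-en-1-yl)-5,7-dimethoxy-2-methyl-4-phenylchroman-2-yl]ethynyl}-3,3-dimethylcyclobutane-1-carboxylate, via alkynyl(dimethyl)alane 18 (not isolated)
Conditions: 17, LiN(SiMe3)2, toluene, −78 °C; Me2AlCl, −78 → 0 °C; then 9, CH2Cl2, −40 → 0 °C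
Reagents that add atoms: none
Why: Organoalane alkynylation of a mixed ketal through the 2-methyl oxocarbenium ion, with no amine base present that could deprotonate the cation; the alkynyl group is delivered to the face anti to both the C5 side chain and the C1′ phenyl group, which sets the quaternary C4 with methyl cis to these groups.

Step 13
Reactants: 19 alkynyl chroman
Product: 20 methyl (1S,2S)-2-{2-[(2S,3R,4R)-3-(3-bromobut-3-en-1-yl)-5,7-dimethoxy-2-methyl-4-phenylchroman-2-yl]ethyl}-3,3-dimethylcyclobutane-1-carboxylate
Conditions: TsNHNH2 (excess, in portions), NaOAc, DME/H2O, 85 °C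
Reagents that add atoms: none
Why: Diimide reduction transfers hydrogen by a concerted syn pathway to the alkyne and then to the derived cis-alkene, whereas the halogen-bearing 1,1-disubstituted bromoalkene is a poor acceptor; no metal is present that could cleave the C–Br bond or the tertiary propargylic C–O bond.

Step 14
Reactants: 20 methyl ester
Product: 21 (1S,2S)-2-{2-[(2S,3R,4R)-3-(3-bromobut-3-en-1-yl)-5,7-dimethoxy-2-methyl-4-phenylchroman-2-yl]ethyl}-3,3-dimethylcyclobutane-1-carboxylic acid
Conditions: LiOH, THF/MeOH/H2O, 40 °C; then 1 M HCl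
Reagents that add atoms: lithium hydroxide, [Li+].[OH-]
Why: Ester saponification; the bromoalkene and aryl ethers are inert to hydroxide, and any epimerisation at C9 is without consequence.

Step 15
Reactants: 21 carboxylic acid
Product: 22 1,3-dioxoisoindolin-2-yl (1S,2S)-2-{2-[(2S,3R,4R)-3-(3-bromobut-3-en-1-yl)-5,7-dimethoxy-2-methyl-4-phenylchroman-2-yl]ethyl}-3,3-dimethylcyclobutane-1-carboxylate
Conditions: N-hydroxyphthalimide, DIC, DMAP (cat.), CH2Cl2, rt
Reagents that add atoms: N-hydroxyphthalimide, O=C1c2ccccc2C(=O)N1O
Why: Carbodiimide (Steglich-type) esterification gives the redox-active ester that serves as the radical precursor for C9.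

Step 16
Reactants: 22 bromoalkene redox-active ester
Product: 23 dimethyl ether of the deformyl target: (1S,4S,5R,9R,1′R) tetracycle with the trans-fused cyclobutane, the 8-methylidene nine-membered ring and the 5,7-dimethoxy-4-phenylchroman
Conditions: NiCl2·glyme (20 mol %), 2,2′-bipyridine (24 mol %), AgNO3 (30 mol %), LiCl, DMF, Mg anode, reticulated vitreous carbon cathode, constant current, rt; 22 added by syringe pump (final about 2 mM)
Reagents that add atoms: none
Why: Proposed new method: cathodically generated low-valent nickel–bipyridine inserts into the C8–Br bond, single-electron reduction of the N-acyloxyphthalimide releases CO2 and phthalimide anion to give the C9 cyclobutyl radical, the alkenylnickel held on the same molecule through C1–C7 captures it, and C(sp2)–C(sp3) reductive elimination forms C8–C9; the closest known reaction is the intermolecular nickel-electrocatalytic decarboxylative alkenylation of redox-active esters with alkenyl bromides, which has not been used to close a nine-membered carbocycle. The ring closes by radical capture at the metal and reductive elimination from a ten-membered nickelacycle, not by radical addition to an alkene, so the slow medium-ring radical cyclisation modes do not apply. The new stereocentre C9 is set here: the cyclobutyl radical is planar, both C9 epimers of 22 converge, and the bond should form on the face anti to the C1–C2 bond because a trans-fused cyclobutane lets the nine-membered ring span two pseudo-equatorial bonds whereas cis fusion would eclipse them. The step needs intramolecular capture to outrun hydrogen-atom abstraction, dimerisation and oligomerisation; this is served by slow addition to high dilution, by the turn that the trans-disposed C4 and C5 chains of the chroman impose, and by a cyclobutyl radical that neither ring-opens nor eliminates.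

Step 17
Reactants: 23 dimethyl ether
Product: 24 5,7-dihydroxy compound (deformyl psidial A)
Conditions: MeMgI (10 equiv), Et2O removed, neat melt, 160 °C; then aq NH4Cl
Reagents that add atoms: none
Why: Grignard-mediated O-demethylation, a nucleophilic cleavage at the methyl carbon used for resorcinol dimethyl ethers of acid-sensitive terpenoids; it should spare the exocyclic alkene and the tertiary chroman ether, which cannot undergo SN2 cleavage.

Step 18
Reactants: 24 diphenol
Product: 25 psidial A
Conditions: POCl3, DMF, EtOAc, 0 °C → rt; then H2O, NaOAc, 60 °C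
Reagents that add atoms: N,N-dimethylformamide, CN(C)C=O; water, O
Why: Double Vilsmeier–Haack formylation at the only two free ring positions (C6 and C8 of the chroman); the free phenols keep the ring nucleophilic after the first iminium has formed, as in the diformylation of phloroglucinol, and the isolated 1,1-disubstituted alkene is far less reactive than the arene.

**Compound list**

1 | 5,7-dimethoxycoumarin | COc1cc(OC)c2ccc(=O)oc2c1 | starting material
2 | phenylboronic acid | OB(O)c1ccccc1 | starting material
3 | (4R)-5,7-dimethoxy-4-phenylchroman-2-one | O=C1C[C@H](c2ccccc2)c2c(OC)cc(OC)cc2O1 | intermediate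
4 | 2,4-dibromobut-1-ene | C=C(Br)CCBr | starting material
5 | 2-bromo-4-iodobut-1-ene | C=C(Br)CCI | intermediate
6 | (3S,4R)-3-(3-bromobut-3-en-1-yl)-5,7-dimethoxy-4-phenylchroman-2-one (trans) | C=C(Br)CC[C@H]1[C@H](c2ccccc2)c2c(OC)cc(OC)cc2OC1=O | intermediate
7 | (3R,4R)-3-(3-bromobut-3-en-1-yl)-5,7-dimethoxy-4-phenylchroman-2-one (cis) | C=C(Br)CC[C@@H]1[C@H](c2ccccc2)c2c(OC)cc(OC)cc2OC1=O | intermediate
8 | (3R,4R)-3-(3-bromobut-3-en-1-yl)-5,7-dimethoxy-2-methylidene-4-phenylchroman | C=C(Br)CC[C@@H]1[C@H](c2ccccc2)c2c(OC)cc(OC)cc2OC1=C | intermediate (not isolated)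
9 | (3R,4R)-3-(3-bromobut-3-en-1-yl)-2,5,7-trimethoxy-2-methyl-4-phenylchroman (C2 anomers) | C=C(Br)CC[C@@H]1[C@H](c2ccccc2)c2c(OC)cc(OC)cc2OC1(C)OC | intermediate
10 | cyclopent-2-enone | O=C1C=CCC1 | starting material
11 | isobutene | C=C(C)C | starting material
12 | cis-6,6-dimethylbicyclo[3.2.0]heptan-2-one (cis-fused racemate) | O=C1CCC2C1CC2(C)C | intermediate
13 | (S)-S-{[(1S,2R,5S)-2-hydroxy-6,6-dimethylbicyclo[3.2.0]heptan-2-yl]methyl}-N-methyl-S-phenylsulfoximine | O[C@]1(C[S@@](=O)(=NC)c2ccccc2)CC[C@H]2[C@@H]1CC2(C)C | intermediate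
14 | (1S,5S)-6,6-dimethylbicyclo[3.2.0]heptan-2-one | O=C1CC[C@H]2[C@@H]1CC2(C)C | intermediate
15 | (1S,5S)-3-hydroxy-6,6-dimethylbicyclo[3.2.0]heptan-2-one (C3 epimers) | O=C1C(O)C[C@H]2[C@@H]1CC2(C)C | intermediate
16 | methyl (1S,2S)-3,3-dimethyl-2-(2-oxoethyl)cyclobutane-1-carboxylate | O=CC[C@H]1[C@@H](C(=O)OC)CC1(C)C | intermediate
17 | methyl (1S,2S)-2-ethynyl-3,3-dimethylcyclobutane-1-carboxylate | C#C[C@H]1[C@@H](C(=O)OC)CC1(C)C | intermediate
18 | dimethyl{[(1S,2S)-2-(methoxycarbonyl)-4,4-dimethylcyclobutyl]ethynyl}alane | C[Al](C)C#C[C@H]1[C@@H](C(=O)OC)CC1(C)C | intermediate (not isolated)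
19 | alkynyl chroman ester (chroman 2R,3R,4R; cyclobutane 1S,2S) | C=C(Br)CC[C@@H]1[C@H](c2ccccc2)c2c(OC)cc(OC)cc2O[C@@]1(C)C#C[C@H]1[C@@H](C(=O)OC)CC1(C)C | intermediate
20 | saturated chroman ester (chroman 2S,3R,4R; cyclobutane 1S,2S) | C=C(Br)CC[C@@H]1[C@H](c2ccccc2)c2c(OC)cc(OC)cc2O[C@@]1(C)CC[C@H]1[C@@H](C(=O)OC)CC1(C)C | intermediate
21 | corresponding cyclobutanecarboxylic acid | C=C(Br)CC[C@@H]1[C@H](c2ccccc2)c2c(OC)cc(OC)cc2O[C@@]1(C)CC[C@H]1[C@@H](C(=O)O)CC1(C)C | intermediate
22 | N-acyloxyphthalimide of 21 (bromoalkene redox-active ester) | C=C(Br)CC[C@@H]1[C@H](c2ccccc2)c2c(OC)cc(OC)cc2O[C@@]1(C)CC[C@H]1[C@@H](C(=O)ON2C(=O)c3ccccc3C2=O)CC1(C)C | intermediate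
23 | dimethyl ether of deformyl psidial A | C=C1CC[C@@H]2[C@H](c3ccccc3)c3c(OC)cc(OC)cc3O[C@@]2(C)CC[C@H]2[C@H]1CC2(C)C | intermediate
24 | deformyl psidial A (5,7-diol) | C=C1CC[C@@H]2[C@H](c3ccccc3)c3c(O)cc(O)cc3O[C@@]2(C)CC[C@H]2[C@H]1CC2(C)C | intermediate
25 | psidial A | C=C1CC[C@@H]2[C@H](c3ccccc3)c3c(O)c(C=O)c(O)c(C=O)c3O[C@@]2(C)CC[C@H]2[C@H]1CC2(C)C | target

**Step count**

Total: 18 steps. Longest linear sequence: 13 steps (steps 6–11, then 12–18, from cyclopent-2-enone).

**Steps most likely to fail, with fallbacks**

1. Step 16 (proposed new method). The C9 radical may be reduced by hydrogen-atom abstraction before the tethered alkenylnickel captures it; intermolecular coupling may give dimers and oligomers; or the ring may close with cis fusion at the cyclobutane. The fallback makes C8–C9 in the established intermolecular mode and closes the nine-membered ring by olefin metathesis at C2–C3. It sets out from alkyne 17 and ketal 9 and returns at 23.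
 - Alkyne 17 is semi-hydrogenated (H2, Pd/CaCO3–Pb(OAc)2, quinoline) to methyl cis-2-ethenyl-3,3-dimethylcyclobutane-1-carboxylate F1.
 - Saponification gives cis-2-ethenyl-3,3-dimethylcyclobutane-1-carboxylic acid F2, and N-hydroxyphthalimide/DIC gives its N-acyloxyphthalimide F3.
 - F3 and the bromoalkene of 9 are coupled under the NiCl2·glyme/bipyridine electrolysis of step 16 at ordinary concentration. The radical is captured anti to the neighbouring vinyl group, which should give the trans-cyclobutane diene ketal F4.
 - Dimethyl(vinyl)alane (from CH2=CHMgBr and Me2AlCl) replaces the ketal methoxy group anti to the C5 and C1′ substituents, as in step 12, to give the C4-vinyl triene F5.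
 - Ring-closing metathesis with the second-generation Hoveyda–Grubbs catalyst at high dilution in hot toluene gives the (Z)-2,3-dehydro macrocycle F6.
 - Diimide reduces the strained ring alkene in preference to the exocyclic methylidene and delivers 23.

2. Step 13. Diimide may also saturate the bromoalkene, or the reduction may stall at the hindered cis-alkene. The fallback carries C8 as a protected carbinol, so that the alkyne is reduced when no other reducible group is present, and makes the bromoalkene afterwards. It sets out from lactone 3 and returns at 20.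
 - Lactone 3 is alkylated as in step 3 with tert-butyl[(4-iodobutan-2-yl)oxy]dimethylsilane to give the trans silyloxybutyl lactone F7.
 - Enolate formation and kinetic protonation as in step 4 give the cis lactone F8.
 - Cp2TiMe2, then MeOH/PPTS, give the methyl ketal F9.
 - Alane 18 gives the alkynyl chroman F10.
 - Exhaustive diimide reduction (or H2 over Rh/Al2O3) gives the saturated silyl ether F11.
 - Bu4NF gives the secondary alcohol F12, and Dess–Martin periodinane the methyl ketone F13.
 - KN(SiMe3)2/PhNTf2 at −78 °C gives the terminal enol triflate F14.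
 - Nickel-catalysed triflate-to-bromide exchange (Ni(cod)2 cat., LiBr) converts F14 into 20.

3. Step 17. The hot Grignard melt may open the tertiary aryl ether of the chroman, or the second demethylation may stop at the phenoxide stage. The fallback formylates first and then removes the methyl groups by chelation to the new aldehydes under mild conditions. It sets out from 23 and returns at 25.
 - NBS (2 equiv, MeCN, 0 °C) brominates the two free arene positions to give the 6,8-dibromo dimethyl ether F15.
 - Double bromine–lithium exchange (t-BuLi, THF, −78 °C) and a DMF quench give psidial A dimethyl ether F16.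
 - MgI2·OEt2 in toluene cleaves the two methyl ethers, each of which is ortho to a formyl group, and gives 25.

**Further compounds**

F1 | step 16 | methyl (1S,2S)-2-ethenyl-3,3-dimethylcyclobutane-1-carboxylate | C=C[C@H]1[C@@H](C(=O)OC)CC1(C)C
F2 | step 16 | (1S,2S)-2-ethenyl-3,3-dimethylcyclobutane-1-carboxylic acid | C=C[C@H]1[C@@H](C(=O)O)CC1(C)C
F3 | step 16 | 1,3-dioxoisoindolin-2-yl (1S,2S)-2-ethenyl-3,3-dimethylcyclobutane-1-carboxylate | C=C[C@H]1[C@@H](C(=O)ON2C(=O)c3ccccc3C2=O)CC1(C)C
F4 | step 16 | methyl ketal carrying the 3-(trans-2-ethenyl-3,3-dimethylcyclobutyl)but-3-enyl chain on C5 | C=C(CC[C@@H]1[C@H](c2ccccc2)c2c(OC)cc(OC)cc2OC1(C)OC)[C@@H]1CC(C)(C)[C@H]1C=C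
F5 | step 16 | C4-vinyl triene | C=C(CC[C@@H]1[C@H](c2ccccc2)c2c(OC)cc(OC)cc2O[C@@]1(C)C=C)[C@@H]1CC(C)(C)[C@H]1C=C
F6 | step 16 | (Z)-2,3-dehydro derivative of 23 | C=C1CC[C@@H]2[C@H](c3ccccc3)c3c(OC)cc(OC)cc3O[C@@]2(C)/C=C\[C@H]2[C@H]1CC2(C)C
F7 | step 13 | (3S,4R)-3-[3-(tert-butyldimethylsilyloxy)butyl]-5,7-dimethoxy-4-phenylchroman-2-one (carbinol epimers) | CC(O[Si](C)(C)C(C)(C)C)CC[C@H]1[C@H](c2ccccc2)c2c(OC)cc(OC)cc2OC1=O
F8 | step 13 | (3R,4R)-3-[3-(tert-butyldimethylsilyloxy)butyl]-5,7-dimethoxy-4-phenylchroman-2-one | CC(O[Si](C)(C)C(C)(C)C)CC[C@@H]1[C@H](c2ccccc2)c2c(OC)cc(OC)cc2OC1=O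
F9 | step 13 | corresponding 2-methoxy-2-methylchroman ketal | CC(O[Si](C)(C)C(C)(C)C)CC[C@@H]1[C@H](c2ccccc2)c2c(OC)cc(OC)cc2OC1(C)OC
F10 | step 13 | alkynyl chroman ester with silyloxybutyl chain | CC(O[Si](C)(C)C(C)(C)C)CC[C@@H]1[C@H](c2ccccc2)c2c(OC)cc(OC)cc2O[C@@]1(C)C#C[C@H]1[C@@H](C(=O)OC)CC1(C)C
F11 | step 13 | saturated chroman ester with silyloxybutyl chain | CC(O[Si](C)(C)C(C)(C)C)CC[C@@H]1[C@H](c2ccccc2)c2c(OC)cc(OC)cc2O[C@@]1(C)CC[C@H]1[C@@H](C(=O)OC)CC1(C)C
F12 | step 13 | corresponding secondary alcohol | CC(O)CC[C@@H]1[C@H](c2ccccc2)c2c(OC)cc(OC)cc2O[C@@]1(C)CC[C@H]1[C@@H](C(=O)OC)CC1(C)C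
F13 | step 13 | corresponding methyl ketone | CC(=O)CC[C@@H]1[C@H](c2ccccc2)c2c(OC)cc(OC)cc2O[C@@]1(C)CC[C@H]1[C@@H](C(=O)OC)CC1(C)C
F14 | step 13 | corresponding terminal enol triflate | C=C(OS(=O)(=O)C(F)(F)F)CC[C@@H]1[C@H](c2ccccc2)c2c(OC)cc(OC)cc2O[C@@]1(C)CC[C@H]1[C@@H](C(=O)OC)CC1(C)C
F15 | step 17 | 6,8-dibromo derivative of 23 | C=C1CC[C@@H]2[C@H](c3ccccc3)c3c(OC)c(Br)c(OC)c(Br)c3O[C@@]2(C)CC[C@H]2[C@H]1CC2(C)C
F16 | step 17 | psidial A dimethyl ether | C=C1CC[C@@H]2[C@H](c3ccccc3)c3c(OC)c(C=O)c(OC)c(C=O)c3O[C@@]2(C)CC[C@H]2[C@H]1CC2(C)C
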